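**Plan**
- Retrosynthesis: the two benzyl ethers and the 4'-O-methyl group come off first. Ring B is then cut at C1'–C2' and C1'–C6', which leaves 2-methylchromone 7 (its methyl carbon is C1') and the symmetrical pyranone 12.
- Enabling feature: ring B has a mirror plane through C1' and C4' and carries oxygen on C3', C4' and C5'. This is the C2–C6 pattern of a 3,5-dialkoxy-4-pyranone whose ring oxygen is exchanged for C1', and C1' can be the acidic methyl carbon of a 2-methylchromone.
- Forward: ring A is bought as 1,2,3,4-tetramethoxybenzene; hydroxylation, ortho-methoxyacetylation and Kostanecki–Robinson closure of ring C give 7. Oxidation, double formylation and acid closure give 12. Ring B is formed last from 7 and 12, followed by O-methylation and hydrogenolysis.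
- Stereochemistry: the target has no stereocentre and no stereogenic double bond, so nothing has to be controlled.

Key step: step 6

Assumption: the enol and alkene geometries of the open-chain compounds 11, 13 and F5 are not fixed by the chemistry and do not matter for ring closure, so their SMILES carry no double-bond geometry; diketone F4 is racemic and enolisable.

**Step 1**
Reactants: 1 1,2,3,4-tetramethoxybenzene
Product: 4 2,3,4,5-tetramethoxyphenol, via aryllithium 2 (not isolated), via dimethyl arylboronate 3 (not isolated)
Conditions: n-BuLi, TMEDA, THF, 0 °C; B(OMe)3, −78 °C → rt; AcOH, 30% H2O2, 0 °C → rt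
Reagents that add atoms: hydrogen peroxide (OO)
Why: Directed ortho-lithiation at one of the two equivalent ring C–H positions next to a methoxy group, borylation and oxidative 1,2-aryl shift from boron to oxygen form a standard one-pot arene hydroxylation.

**Step 2**
Reactants: 4 2,3,4,5-tetramethoxyphenol
Product: 6 1-(2-hydroxy-3,4,5,6-tetramethoxyphenyl)-2-methoxyethan-1-one, via difluoroboron chelate 5 (not isolated)
Conditions: MeOCH2CO2H, BF3·OEt2, 80 °C; then H2O/MeOH, 60 °C
Reagents that add atoms: methoxyacetic acid (COCC(=O)O)
Why: BF3-promoted Friedel–Crafts acylation of the phenol with the free acid should go to the single unsubstituted ring position (ortho to OH) and rest at the difluoroboron chelate 5, which is hydrolysed on work-up.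

**Step 3**
Reactants: 6 1-(2-hydroxy-3,4,5,6-tetramethoxyphenyl)-2-methoxyethan-1-one
Product: 7 3,5,6,7,8-pentamethoxy-2-methyl-4H-chromen-4-one
Conditions: Ac2O, NaOAc, 170 °C
Reagents that add atoms: acetic anhydride (CC(=O)OC(C)=O)
Why: In the Kostanecki–Robinson reaction, O-acetylation, intramolecular acyl transfer to the α-methoxy enolate and cyclodehydration should close ring C with the acetyl methyl as the 2-methyl group, the α-methoxy group blocking any 3-acylation.

**Step 4**
Reactants: 8 1,3-bis(benzyloxy)propan-2-ol
Product: 9 1,3-bis(benzyloxy)propan-2-one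
Conditions: catalytic TEMPO, catalytic KBr, NaOCl, NaHCO3, CH2Cl2/H2O, 0 °C
Reagents that add atoms: none
Why: Anelli oxidation through the oxoammonium form of TEMPO converts the secondary alcohol into the ketone without touching the benzyl ethers.

**Step 5**
Reactants: 9 1,3-bis(benzyloxy)propan-2-one; 10 ethyl formate
Product: 12 3,5-bis(benzyloxy)-4H-pyran-4-one, via bis(hydroxymethylene) ketone 11 (not isolated)
Conditions: NaH (2.5 equiv), THF, 0 °C → rt; then conc HCl, EtOH, 50 °C
Reagents that add atoms: none
Why: Twofold crossed Claisen formylation at the two alkoxy-activated α-methylene groups gives the bis(hydroxymethylene) ketone, which on acidification cyclises by hemiacetal formation and dehydration, the established route to 3,5-disubstituted 4-pyranones.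

**Step 6**
Reactants: 7 3,5,6,7,8-pentamethoxy-2-methyl-4H-chromen-4-one; 12 3,5-bis(benzyloxy)-4H-pyran-4-one
Product: 14 2-[3,5-bis(benzyloxy)-4-hydroxyphenyl]-3,5,6,7,8-pentamethoxy-4H-chromen-4-one, via open-chain formyl enol 13 (not isolated)
Conditions: KOtBu (3 equiv), t-BuOH/THF, rt → 70 °C; then 1 M HCl
Reagents that add atoms: none
Why: Proposed new method: tert-butoxide reversibly deprotonates the 2-methyl group of 7 to a chromone-conjugated (vinylogous) carbanion that adds in conjugate fashion to C2 of pyranone 12, and E1cB expulsion of the ring oxygen opens the adduct to the formyl enolate of 13; the CH2 group of 13, now allylic to the dienone and still conjugated to the chromone, is deprotonated again and attacks the formyl carbon, after which loss of water and dienone–phenol tautomerisation should deliver the phenoxide of 14. The closest known reaction type is the tert-butoxide-mediated conversion of 4H-pyran-4-one and of pyrylium salts into para-substituted phenols and benzenes by nitromethane or malonate carbanions, combined with the base-mediated lateral condensation of 2-methylchromones with aldehydes; new here are the vinylogous ketone carbanion as the one-carbon donor and the 3,5-dialkoxy substitution of the pyranone. Ring B, the only ring formed, closes by a 6-(enolendo)-exo-trig intramolecular aldol addition of the former methyl carbon (C1') to the formyl carbon (C6'), the C1'–C2' bond having been made in the preceding conjugate addition. No stereocentre is created, since all six ring carbons end up sp2. The step needs conjugate addition at C2 in preference to addition at the C4 carbonyl and reaction through the lateral carbon only: carbonyl addition to a vinylogous ester flanked by two benzyloxy groups is reversible in alkoxide/alcohol whereas ring opening to the stabilised formyl enolate is a thermodynamic sink, the 2-methyl group is the only acidic C–H of 7, and the mirror symmetry of 12 with unsubstituted C2 and C6 allows only one regioisomer.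

**Step 7**
Reactants: 14 2-[3,5-bis(benzyloxy)-4-hydroxyphenyl]-3,5,6,7,8-pentamethoxy-4H-chromen-4-one
Product: 15 2-[3,5-bis(benzyloxy)-4-methoxyphenyl]-3,5,6,7,8-pentamethoxy-4H-chromen-4-one
Conditions: MeI, K2CO3, DMF, rt
Reagents that add atoms: iodomethane (CI)
Why: Williamson O-methylation of the only free phenol, made more acidic by the para chromone ring, should be clean despite the two flanking benzyloxy groups.

**Step 8**
Reactants: 15 2-[3,5-bis(benzyloxy)-4-methoxyphenyl]-3,5,6,7,8-pentamethoxy-4H-chromen-4-one
Product: 16 3',5'-dihydroxy-3,5,6,7,8,4'-hexamethoxyflavone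
Conditions: H2 (1 atm), 10% Pd/C, EtOAc/MeOH, rt
Reagents that add atoms: none
Why: Hydrogenolysis of benzyl aryl ethers over palladium on carbon should leave the aryl methyl ethers and the tetrasubstituted, electron-rich C2=C3 bond of the chromone untouched.

**Compound list**
1 | 1,2,3,4-tetramethoxybenzene | COc1ccc(OC)c(OC)c1OC | starting material
2 | 2,3,4,5-tetramethoxyphenyllithium (formed in situ) | [Li]c1cc(OC)c(OC)c(OC)c1OC | intermediate
3 | dimethyl (2,3,4,5-tetramethoxyphenyl)boronate (formed in situ) | COB(OC)c1cc(OC)c(OC)c(OC)c1OC | intermediate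
4 | 2,3,4,5-tetramethoxyphenol | COc1cc(O)c(OC)c(OC)c1OC | intermediate
5 | difluoroboron O,O-chelate of ketone 6, boron bound to the phenolic and the ketone oxygen (formed in situ) | COCC1=[O+][B-](F)(F)Oc2c(OC)c(OC)c(OC)c(OC)c12 | intermediate
6 | 1-(2-hydroxy-3,4,5,6-tetramethoxyphenyl)-2-methoxyethan-1-one | COCC(=O)c1c(O)c(OC)c(OC)c(OC)c1OC | intermediate
7 | 3,5,6,7,8-pentamethoxy-2-methyl-4H-chromen-4-one | COc1c(C)oc2c(OC)c(OC)c(OC)c(OC)c2c1=O | intermediate
8 | 1,3-bis(benzyloxy)propan-2-ol | OC(COCc1ccccc1)COCc1ccccc1 | starting material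
9 | 1,3-bis(benzyloxy)propan-2-one | O=C(COCc1ccccc1)COCc1ccccc1 | intermediate
10 | ethyl formate | CCOC=O | starting material
11 | 2,4-bis(benzyloxy)-1,5-dihydroxypenta-1,4-dien-3-one (formed in situ, first as its disodium salt) | O=C(C(OCc1ccccc1)=CO)C(OCc1ccccc1)=CO | intermediate
12 | 3,5-bis(benzyloxy)-4H-pyran-4-one | O=c1c(OCc2ccccc2)cocc1OCc1ccccc1 | intermediate
13 | 2-[3,5-bis(benzyloxy)-6-hydroxy-4-oxohexa-2,5-dien-1-yl]-3,5,6,7,8-pentamethoxy-4H-chromen-4-one (formed in situ as its enolate) | COc1c(CC=C(OCc3ccccc3)C(=O)C(OCc4ccccc4)=CO)oc2c(OC)c(OC)c(OC)c(OC)c2c1=O | intermediate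
14 | 2-[3,5-bis(benzyloxy)-4-hydroxyphenyl]-3,5,6,7,8-pentamethoxy-4H-chromen-4-one | Oc1c(OCc2ccccc2)cc(-c2oc3c(OC)c(OC)c(OC)c(OC)c3c(=O)c2OC)cc1OCc1ccccc1 | intermediate
15 | 2-[3,5-bis(benzyloxy)-4-methoxyphenyl]-3,5,6,7,8-pentamethoxy-4H-chromen-4-one | COc1c(OCc2ccccc2)cc(-c2oc3c(OC)c(OC)c(OC)c(OC)c3c(=O)c2OC)cc1OCc1ccccc1 | intermediate
16 | 3',5'-dihydroxy-3,5,6,7,8,4'-hexamethoxyflavone, 2-(3,5-dihydroxy-4-methoxyphenyl)-3,5,6,7,8-pentamethoxy-4H-chromen-4-one | COc1c(O)cc(-c2oc3c(OC)c(OC)c(OC)c(OC)c3c(=O)c2OC)cc1O | target

**Step count**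
Total: 8 steps. Longest linear sequence: 6 steps (1, 2, 3, 6, 7, 8); the pyranone branch (steps 4 and 5) joins at step 6.

**Steps most likely to fail**

Step 6. The lateral carbanion may add only reversibly at the C4 carbonyl or not at all at the alkoxy-substituted C2 of the pyranone. The opened formyl enolate may also fail to re-close, or alkoxide may open the chromone ring. The fallback uses known chemistry, sets out from ketone 6 and returns at 15. Commercial methyl 3,5-dihydroxy-4-methoxybenzoate would be benzylated (BnBr, K2CO3, DMF) to methyl 3,5-bis(benzyloxy)-4-methoxybenzoate F1 and saponified (LiOH, THF/H2O) to 3,5-bis(benzyloxy)-4-methoxybenzoic acid F2. Esterification of the phenol of 6 with this acid (EDC·HCl, DMAP, CH2Cl2) should give 2-(methoxyacetyl)-3,4,5,6-tetramethoxyphenyl 3,5-bis(benzyloxy)-4-methoxybenzoate F3. Baker–Venkataraman rearrangement (LiN(SiMe3)2, THF, −78 → 0 °C) should then give 1-[3,5-bis(benzyloxy)-4-methoxyphenyl]-3-(2-hydroxy-3,4,5,6-tetramethoxyphenyl)-2-methoxypropane-1,3-dione F4. Cyclodehydration (TsOH, toluene, 80 °C) closes ring C to flavone 15, which enters step 8; steps 3 to 7 are then not needed.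

Step 5. The second formylation may stall at the mono-formyl enolate because a dianion is required, and the α-alkoxy ketone may self-condense under the strongly basic conditions. The fallback sets out from 9 and returns at 12. Heating 9 with excess tert-butoxybis(dimethylamino)methane (neat, 100 °C) should give, under neutral conditions and without any dianion, 2,4-bis(benzyloxy)-1,5-bis(dimethylamino)penta-1,4-dien-3-one F5. Aqueous HCl in THF then hydrolyses one enamine and closes the ring with loss of dimethylamine to give 12.

Step 2. Acylation may stop at oxygen without transfer of the acyl group to carbon, and the Lewis acid may cleave the methyl ether ortho to the new ketone by chelation. The fallback sets out from 4 and returns at 6. The phenol is protected (MOMCl, i-Pr2NEt, CH2Cl2) as 1-(methoxymethoxy)-2,3,4,5-tetramethoxybenzene F6. Lithiation with n-BuLi (THF, 0 °C) at the only ring C–H, which lies between the MOM ether and a methoxy group, gives [2-(methoxymethoxy)-3,4,5,6-tetramethoxyphenyl]lithium F7. Acylation with N-methoxy-N-methyl-2-methoxyacetamide gives 2-methoxy-1-[2-(methoxymethoxy)-3,4,5,6-tetramethoxyphenyl]ethan-1-one F8. HCl in MeOH then removes the MOM group to give 6.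

**Further compounds**
F1 | step 6 | methyl 3,5-bis(benzyloxy)-4-methoxybenzoate | COC(=O)c1cc(OCc2ccccc2)c(OC)c(OCc2ccccc2)c1
F2 | step 6 | 3,5-bis(benzyloxy)-4-methoxybenzoic acid | OC(=O)c1cc(OCc2ccccc2)c(OC)c(OCc2ccccc2)c1
F3 | step 6 | 2-(methoxyacetyl)-3,4,5,6-tetramethoxyphenyl 3,5-bis(benzyloxy)-4-methoxybenzoate | COCC(=O)c1c(OC(=O)c2cc(OCc3ccccc3)c(OC)c(OCc3ccccc3)c2)c(OC)c(OC)c(OC)c1OC
F4 | step 6 | 1-[3,5-bis(benzyloxy)-4-methoxyphenyl]-3-(2-hydroxy-3,4,5,6-tetramethoxyphenyl)-2-methoxypropane-1,3-dione (racemic, enolisable) | COC(C(=O)c1cc(OCc2ccccc2)c(OC)c(OCc2ccccc2)c1)C(=O)c1c(O)c(OC)c(OC)c(OC)c1OC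
F5 | step 5 | 2,4-bis(benzyloxy)-1,5-bis(dimethylamino)penta-1,4-dien-3-one | CN(C)C=C(OCc1ccccc1)C(=O)C(OCc1ccccc1)=CN(C)C
F6 | step 2 | 1-(methoxymethoxy)-2,3,4,5-tetramethoxybenzene | COCOc1cc(OC)c(OC)c(OC)c1OC
F7 | step 2 | [2-(methoxymethoxy)-3,4,5,6-tetramethoxyphenyl]lithium | COCOc1c([Li])c(OC)c(OC)c(OC)c1OC
F8 | step 2 | 2-methoxy-1-[2-(methoxymethoxy)-3,4,5,6-tetramethoxyphenyl]ethan-1-one | COCC(=O)c1c(OCOC)c(OC)c(OC)c(OC)c1OC
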